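The earlier runs and the new flask are calculated with made-up constants; noise was put on by code.

Amounts first: with 0.34 M of substrate the alder run ended at 21.0% target, and with 0.75 M the larch run ended at 12.2%, each as a percentage of its own charge.

| flask | substrate | gas phase | remark | time |
|---|---|---|---|---|
| alder | 0.34 M | 29 mM (held) | run made earlier |  |
| larch | 0.75 M | 29 mM (held) | run made earlier |  |
| flask | 0.50 M | 29 mM (held) |  | 12 min |

| run | time / min | target / % | substrate / % |
|---|---|---|---|
| alder | 0.500 | 6.1 | 69.3 |
| alder | 0.833 | 9.2 | 52.7 |
| alder | 1.33 | 13.8 | 34.1 |
| alder | 2.00 | 17.2 | 17.8 |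
| alder | 3.00 | 19.9 | 6.1 |
| alder | 5.00 | 21.1 | 0.2 |
| alder | 8.00 | 21.0 | 0.6 |
| larch | 0.417 | 3.4 | 76.1 |
| larch | 1.00 | 6.2 | 48.9 |
| larch | 2.00 | 9.4 | 19.7 |
| larch | 3.00 | 11.0 | 7.7 |
| larch | 4.00 | 11.2 | 2.2 |
| larch | 6.00 | 12.1 | 0 |
| larch | 8.00 | 12.2 | 0.1 |

(scatter of a reading: 0.3 percentage points)

- at the start none of the gas phase is in solution

- red: doubling the transfer coefficient of the gas phase, all else as stated
- ochre: doubling the saturation concentration of gas phase, all else as stated

* the target standing at 12 min, as a percentage of the substrate charged
* the change that raises the amount of target at 12 min, in percent of the substrate charged most ("none" if none brings more than 2 percentage points) (red / ochre / none)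
* amount of target at 12 min, in percent of the substrate charged, after red

We read the rates and leave the large flow of substrate aside, reckoning only the small share that becomes target.

1. At the start of the alder run, substrate falls by 0.614 min⁻¹ of the charge and target rises by 0.122 min⁻¹, so the reading gives a share, or selectivity, of 19.9%.

2. Between 3.00 min and 5.00 min the two rates read 0.0295 min⁻¹ and 0.00600 min⁻¹. On these readings the substrate rate has fallen about 20.8-fold. The late share reads 20.3%, but it rests on a target rise of 1.2 percentage points with a scatter of 0.3 points in each reading, so it is too rough to tell whether the share has moved.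

3. The accumulated slowing ends the alder run: its last two target readings differ by 0.1 points, less than the scatter. We therefore take the end value as the answer at 12 min.

4. From the alder run to the larch run the charge is multiplied by 2.21 and the end yield is divided by 1.72. We call the reciprocal of the end yield the price, the substrate charged per target kept. Our assumption is that the price rises in a straight line, and the price slope, its rise per molar of substrate charged, reads 8.38 M⁻¹.

5. At 0.50 M the price is 6.10, so we expect 16.4%.

The forecast says 16.4% (15.4% to 17.4%), noting “Final yield falls with charge”, names ochre as the best change, and gives 24% (18% to 28%) after red.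

The flask gives 16.9%. The best change is ochre, which gains 10 points against 3.2 points for red, and red gives 20.1%.

    gas phase ⇌ dissolved gas, rate k1*(csat - [dissolved gas]) (kL = 0.0660 s⁻¹)
    substrate + dissolved gas → target (k = 0.260 M⁻¹ s⁻¹)
    substrate → side product A (k = 0.00900 s⁻¹)
    substrate + target → side product B (k = 0.0350 M⁻¹ s⁻¹)

The flask has come to rest. At 6.00 min substrate stands at 0.210%, and at our price that remainder is worth 0.034 points of target. Target reads 16.9% then, 16.9% at 24.0 min and 16.9% at 120 min, so ten times the time changes nothing.

On the neighbour flask with 0.85 M of substrate, the slope carried from this flask's price gives 11.3%. The computed neighbour flask gives 11.2%.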